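The data stem from a simulated flask for substances that don't exist; the scatter is artificial.

**Easy step.** In the alpha run the starting material stands at 6.7 % after 2.50 h, so I treat each flask as beginning with intermediate A, one coupling partner bound per starting material.

common to all: starting material 0.24 M

| flask | coupling partner | remark | time |
|---|---|---|---|
| alpha | 1 M | run made earlier |  |
| beta | 1.6 M | run made earlier |  |
| west | 0.720 M |  | 20 h |
| south | 0.720 M |  | 30 h |

| run | time / h | intermediate A / % | intermediate E / % | intermediate D / % | starting material / % | product / % |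
|---|---|---|---|---|---|---|
| alpha | 0.833 | 57.0 | 0.1 | 0 | 37.1 | 0.5 |
| alpha | 2.50 | 68.7 | 0.2 | 1.2 | 6.7 | 0.4 |
| alpha | 4.00 | 62.3 | 0.7 | 4.1 | 1.5 | 1.4 |
| alpha | 6.00 | 52.9 | 1.3 | 10.1 | 0.5 | 3.6 |
| alpha | 10.0 | 39.3 | 5.8 | 20.6 | 0.3 | 8.1 |
| alpha | 12.0 | 34.6 | 8.6 | 25.4 | 0 | 9.8 |
| beta | 0.833 | 66.7 | 0 | 0 | 19.2 | 0.1 |
| beta | 2.50 | 56.2 | 0 | 3.0 | 1.2 | 1.2 |
| beta | 4.00 | 44.2 | 1.2 | 8.2 | 0.4 | 2.6 |
| beta | 6.00 | 33.0 | 2.9 | 15.9 | 0.1 | 5.6 |
| beta | 10.0 | 20.8 | 8.8 | 29.1 | 0 | 11.2 |
| beta | 12.0 | 15.9 | 12.6 | 34.2 | 0.1 | 13.8 |

(readings scatter by 0.3 percentage points)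

- which of these there is most of at the end, counted by the starting material in it, west (intermediate D / intermediate A / product / intermediate E)
- which of these there is most of at the end, counted by the starting material in it, south (intermediate D / intermediate A / product / intermediate E)
- amount of the one of these that there is most of at the end, in percent of the starting material charged, west
- amount of the one of these that there is most of at the end, in percent of the starting material charged, south

**Partner budget.** Between 6.00 h and 12.0 h intermediate A loses 0.0708 h⁻¹ in alpha and 0.122 h⁻¹ in beta, faster with more partner. So I suppose that leaving A costs a second partner. With a the share still A, free c(coupling partner) is the partner charge minus the starting charge times (2 − a).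

**Two runs.** That budget gives 0.625 M free in alpha and 1.18 M in beta, twice as much. Dividing each loss by its free partner gives 0.113 L mol⁻¹ h⁻¹ and 0.103 L mol⁻¹ h⁻¹. These come from different runs and lie close, so I trust their mean, 0.108 L mol⁻¹ h⁻¹. I call it κ, the loss of A per hour per unit of free partner, a second-order constant; κ times free partner is the pseudo-first-order constant of the moment, and it changes as partner falls.

**Joining ends.** Integrating from a full charge of A towards the far end, where free partner is 0.240 M, I get 42.3 % of A in west and 29.8 % in south. Intermediate D took 56.4 % of the D, E and product in beta at 12.0 h. Applied to everything no longer A, that share gives D 32.5 % in west, behind A, and 39.6 % in south, ahead of A. This south figure runs high, since part of the material stays unseen.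

**Forecast.** The forecast differs in south, naming intermediate A at 31 % (26 % to 36 %) for west and intermediate E at 32 % (25 % to 38 %) for south, with the line “D then goes to E”.

**The flask.** West ends with intermediate A at 36.5 %; south ends with intermediate D at 35.0 %, and A at 24.9 %.

    starting material + coupling partner → intermediate A (k = 1.32 L mol⁻¹ h⁻¹)
    coupling partner + intermediate A ⇌ intermediate B (K = 1.30 L mol⁻¹, k = 0.265 L mol⁻¹ h⁻¹)
    intermediate B → intermediate C (k = 0.226 h⁻¹)
    intermediate C → intermediate D (k = 0.452 h⁻¹)
    intermediate C → product (k = 0.137 h⁻¹)
    intermediate D ⇌ intermediate E (K = 0.530, k = 0.131 h⁻¹)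

The gap in A between south and west comes from the difference in time: south stopped at west's time holds 36.5 % of A instead of 24.9 %. West's own loss from 10.0 h to 20.0 h gives κ as 0.119 L mol⁻¹ h⁻¹. On a neighbour, the south flask charged with 0.14 M of starting material, κ gives 19.3 %, and that flask holds 15.3 % of intermediate A.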